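## Structural features

The target is a biflavone in which two C15 units are joined by a single carbon–carbon bond. Unit 1 is 5-hydroxy-7-methoxy-2-(4-hydroxyphenyl)chromen-4-one (benzo ring A, pyranone ring C, aryl ring B) and carries the link at C3. Unit 2 is luteolin (benzo ring D, pyranone ring F, catechol ring E) and carries it at C6''. There is no stereogenic carbon; the C3–C6'' axis has four ortho substituents (C2 aryl and C4 carbonyl on one side, the C5'' and C7'' hydroxyls on the other) and may rotate slowly, but no axial descriptor is specified. Five phenols stand beside one methyl ether at C7, so every other oxygen must travel under a group that can be removed without touching O–CH3. The sensitive parts are the electron-rich ring D (an ambident O/C nucleophile, easily oxidised as its anion), the catechol, and the two pyranones, which open at C2 in hot hydroxide. The real difficulty is the congested aryl–aryl bond at C3 and the choice of C6'' over C8''. Ring D is a phloroglucinol in which C6'' lies between the oxygen-bearing carbons C5'' and C7'' with C8a''–O para to it. It therefore maps onto a 3,5-dioxohexanoate whose C6 is a methylene already bonded to C3 of unit 1; the key step closes it by a Claisen condensation to a symmetric 2-arylphloroglucinol, and building ring F through its unique para oxygen can then give only the 6'' linkage.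

## Logic of the disconnections

**22 from 21.** Cut: the six O–benzyl bonds. Every oxygen except the C7 methyl ether carries the same group, so one hydrogenolysis ends the synthesis. Gain: phenols, catechol and peri hydroxyls are silent during all C–C bond formation. Demand: the forward step must spare O–CH3 and both pyranone C2=C3 bonds.

**21 from 19.** Cut: C4''–C4a'', the aryl ketone bond of ring F. The attacked carbon is ortho to the ether oxygen of a tri-oxygenated arene, and the two candidate carbons are equivalent by the symmetry of ring D, so no regiochemical choice exists. Gain: ring F disappears and unit 2 becomes an aryl vinyl ether. Demand: the carboxyl group must reach the arene (cis to the aryloxy group, or able to isomerise), and the activation must be mild enough for six benzyl ethers.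

**19 from 17 by way of 18.** Cuts: the acid O–H back to its methyl ester, and the two O–benzyl bonds at the future C5'' and C7''. Free hydroxyls there would be acylated by the activating agent and would deactivate ring D toward ring closure; as benzyl ethers they leave in the final hydrogenolysis. This is an addition to the design that costs one step. Gain: the only distinction ring D ever needs is para versus ortho oxygen. Demand: O- over C-alkylation on an electron-rich ring, and saponification without displacement of the aryloxy group.

**17 from 12 and 16.** Cut: O1''–C2'', the aryl–O–vinyl bond. This is the convergent join; 16 delivers C2'', C3'', C4'' and ring E in one piece. Gain: 12 is a symmetric triol and 16 a simple alkynoate. Demand: the conjugate addition must go through the para oxygen of 12, not an ortho oxygen or a ring carbon.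

**16 from 13 by way of 14.** Cuts: the alkyne–ester C–C bond and the C≡C bond, back to an aldehyde. Gain: a commercial aldehyde that already carries both benzyl ethers. Demand: organolithium chemistry compatible with benzyl ethers at low temperature.

**12 from 11 (key disconnection).** Cut: C6''–C7'', which opens ring D to a 3,5-dioxo ester chain. The cut is made here because C6'' then becomes an sp3 methylene on C3 of unit 1, and the hindered biaryl bond is reduced to an ordinary C–CH2 bond. Gain: one ring and the whole biaryl problem. Demand: in the forward step C6 must attack the ester carbon (C-cyclisation) in preference to lactonisation through oxygen, under conditions that unit 1 survives.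

**11 from 7 and 8.** Cut: the C4–C5 bond of the hexanoate chain, between an acyl carbon and the terminal carbon of an acetoacetate unit. Gain: a flavone-3-acetic acid and a bulk C4 ester. Demand: acylation at the gamma carbon of the acetoacetate dianion must outrun proton transfer from the acidic methylene of the activated acid.

**7 from 4 and 5 by way of 6.** Cuts: O1–C2 of ring C (cyclodehydration) and the C3–CH2 bond (alkylation of the 1,3-diketone carbon). Gain: the acetic acid side arm is installed on the most acidic carbon of an open-chain precursor, not on a finished flavone. Demand: C-alkylation must beat O-alkylation of the one free phenol, and the acid step must spare the benzyl ethers.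

**4 from 2 and 3; 2 from 1.** Cuts: the C–C bond between the diketone methylene and the aroyl carbon, then one O–benzyl bond. 1 already has O–CH3 at the future C7 and two equivalent hydroxyls, so one benzylation differentiates all three oxygens of ring A. Demand: mono-benzylation, and C-acylation of the ketone enolate.

## Other disconnections considered

**Alternative 1:** The cut is C4a''–C8a'' of ring D in chalcone A1, which opens ring D to a tetraketide stored as the 4-hydroxy-2-pyranone A2. In the forward sense Mg(OMe)2 in methanol would open the lactone of A2 to a chelated 3,5,7-trioxo ester, whose C6 carbanion condenses with the ester carbon to give A1. Oxidative closure of the chalcone and debenzylation would follow.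
- In favour: the nucleophilic carbon lies between two carbonyls and is unhindered, because the flavone sits on a spectator carbon. On mechanism this is better than the chosen plan, where C6 is activated by one ketone only and flanked by unit 1.
- In favour: the cinnamoyl arm brings every carbon of rings F and E, so fewer operations remain after the key step. On step economy after the key step it is also better.
- Against: in A1 two hydroxyls flank the acyl group, so flavone closure can use either, and nothing in the structure decides between the 6'' and 8'' linkage. The chosen plan settles this point through the para oxygen.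
- Against: A2 needs acylation at a carbon that already bears the flavone and sits between two carbonyls, and its enone terminus invites Michael and aldol side reactions. A tetraketide also has an aldol folding mode that the triketide of the chosen plan lacks.
- On structure the two plans are equal in that both build ring D from a polyketide chain and avoid any biaryl coupling.

**Alternative 2:** The cut is C4''–C4a'' of ring F in hexabenzyl ether A3, back to the β-aryloxycinnamic acid A4. In the forward sense the acid, as its mixed trifluoroacetic anhydride, would acylate the ortho carbon of its own aryloxy ring.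
- In favour: the closure is late, mild and free of regiochemical choice because the two ortho carbons are symmetry-equivalent. The chosen plan uses exactly this closure as step 12 (A3 is compound 21 and A4 is compound 19), so on this step the two are equal.
- Against: as the strategy-defining cut it simplifies only ring F. The C3–C6'' bond and ring D must then come from elsewhere, most directly a cross-coupling at C3 of unit 1 with a 2,6-dioxygenated aryl-metal partner. That is a four-ortho-substituted coupling with a partner prone to protodemetalation, and it needs a separately differentiated para oxygen.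
- Such a coupling route could be more convergent, and on that point it is potentially better. On mechanism the chosen plan carries less risk at the biaryl bond, and the overall step counts would be similar.

**Alternative 3:** The cut removes three bonds of ring D (C5''–C6'', C7''–C8'', C4a''–C5''), back to a triisopropylsiloxyalkyne on C3 of unit 1, A6, and 3-(4-methoxybenzyloxy)cyclobutenone A7. In the forward sense heating would open A7 to a vinylketene, which adds across the alkyne. The new vinylcyclobutenone would reopen, undergo six-electron closure and tautomerise to the resorcinol derivative A5.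
- In favour: the conditions are neutral and thermal, with no alkoxide, which is better for the pyranone of unit 1.
- In favour: the three oxygens of ring D emerge fully differentiated, with the future O1'' alone under the 4-methoxybenzyl group. This is better than the chosen plan at the one point where that plan relies on site selectivity (step 9).
- Against: A6 is an ynol silyl ether on a flavone. Its usual preparations use ester homologation with strong organolithium bases that the pyranone would not tolerate, and the alkyne is very hindered for the cycloaddition. A7 needs its own synthesis, and the distinction between the free hydroxyl and the silyl ether in A5 is not needed.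
- Three skeletal bonds are formed instead of one, but the route to the two components would be clearly longer. On step economy and on access to the precursor the chosen plan is ahead; on avoiding a biaryl coupling the two are equal.

Key step: step 6

Assumption: since no axial descriptor is specified, the C3–C6'' axis is treated as stereochemically undefined; it first becomes stereogenic in step 12 and is formed as the racemate.

Remark: the vinyl ethers 17–20 are drawn as the Z isomers expected from anti addition; the E isomers would converge in step 12.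

## Route

Step 1
Reactants: 1 1-(2,6-dihydroxy-4-methoxyphenyl)ethanone
Product: 2 1-[2-(benzyloxy)-6-hydroxy-4-methoxyphenyl]ethanone
Conditions: BnBr (1.05 equiv), K2CO3 (1.1 equiv), acetone, reflux
Reagents that add atoms: benzyl bromide, BrCc1ccccc1
Why: Williamson mono-benzylation of one of two equivalent phenols; after the first alkylation the remaining hydroxyl is locked in a hydrogen bond to the ketone and should react much more slowly.

Step 2
Reactants: 2 1-[2-(benzyloxy)-6-hydroxy-4-methoxyphenyl]ethanone; 3 4-(benzyloxy)benzoyl chloride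
Product: 4 1-[2-(benzyloxy)-6-hydroxy-4-methoxyphenyl]-3-[4-(benzyloxy)phenyl]propane-1,3-dione
Conditions: LiN(SiMe3)2 (3.2 equiv), THF, −78 → −10 °C; 3, −78 °C → rt; aq HCl
Reagents that add atoms: none
Why: Claisen-type C-acylation of the dilithio species (phenoxide plus ketone enolate) by the aroyl chloride, the one-flask equivalent of O-aroylation and Baker–Venkataraman rearrangement; the third equivalent of base absorbs the acidic diketone product.

Step 3
Reactants: 4 the 1,3-diketone; 5 tert-butyl bromoacetate
Product: 6 tert-butyl 3-[2-(benzyloxy)-6-hydroxy-4-methoxybenzoyl]-4-[4-(benzyloxy)phenyl]-4-oxobutanoate (racemic)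
Conditions: K2CO3 (1.2 equiv), acetone, 50 °C
Reagents that add atoms: none
Why: C-alkylation of a 1,3-diketone enolate by an α-bromo ester; the remaining phenol is chelated to the aryl ketone and flanked by the acyl group, so its O-alkylation should be slow; the new stereocentre is racemic and is erased in step 4.

Step 4
Reactants: 6 the alkylated diketone
Product: 7 2-{5-(benzyloxy)-2-[4-(benzyloxy)phenyl]-7-methoxy-4-oxo-4H-chromen-3-yl}acetic acid
Conditions: TFA/CH2Cl2 (1:1), 0 °C → rt
Reagents that add atoms: none
Why: Acid-catalysed addition of the phenol to the 4-benzyloxybenzoyl carbonyl and loss of water (cyclodehydration of a 2-hydroxyaryl 1,3-diketone to a flavone), with acidolysis of the tert-butyl ester in the same flask; benzyl aryl ethers tolerate TFA at room temperature.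

Step 5
Reactants: 7 the flavone-3-acetic acid; 8 methyl acetoacetate
Product: 11 methyl 6-{5-(benzyloxy)-2-[4-(benzyloxy)phenyl]-7-methoxy-4-oxo-4H-chromen-3-yl}-3,5-dioxohexanoate, via acyl imidazole 9 (not isolated), via acetoacetate dianion 10 (not isolated)
Conditions: 7, CDI (1.1 equiv), THF, rt; 8 (3.5 equiv), NaH then n-BuLi, THF, 0 °C; combine at −78 → −20 °C; cold aq HCl
Reagents that add atoms: none
Why: Huckin–Weiler dianion chemistry: the gamma carbon of the acetoacetate dianion is acylated by the imidazolide (Claisen-type acylation) to give the 3,5-dioxo ester; the excess of dianion covers the imidazole freed on activation and the acidic product, each of which quenches one equivalent.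

Step 6
Reactants: 11 the 3,5-dioxo ester
Product: 12 5-(benzyloxy)-2-[4-(benzyloxy)phenyl]-7-methoxy-3-(2,4,6-trihydroxyphenyl)-4H-chromen-4-one
Conditions: NaOMe (6 equiv), dry MeOH/THF, 65 °C, argon; aq HCl
Reagents that add atoms: none
Why: Methoxide converts 11 into its diketonate and, in equilibrium, into the enolate at C6, the methylene alpha to the C5 ketone and allylic to C2=C3 of unit 1; this carbanion adds to the ester carbon C1 and methoxide is expelled, an intramolecular Claisen (Dieckmann-type) condensation of the kind known for 3,5-dioxoalkanoates going to phloroglucinols. Ring D closes in the 6-exo-trig mode through the new C6''–C7'' bond, and the cyclohexane-1,3,5-trione tautomerises at once to the 2-arylphloroglucinol, whose deprotonation in the medium makes the closure irreversible. No stereocentre is formed, and because ring D of 12 is symmetric the biaryl axis is not yet stereogenic. The selectivity needed is C- over O-cyclisation: attack of the C5 enolate oxygen on C1 would give a 6-substituted 4-hydroxy-2-pyranone, but in methanolic methoxide that lactone can reopen to the ester whereas the aromatic carbocycle is the thermodynamic sink. No other carbocyclisation competes, since every other carbanion–carbonyl pairing within the chain would close a four-membered ring, so the triketide has no aldol mode. The congested C3–C6'' bond is not made here; it is already present as the C3–CH2 bond of 11. Dry, oxygen-free conditions protect the pyranone of unit 1 from hydroxide cleavage and the phloroglucinolate from autoxidation.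

Step 7
Reactants: 13 3,4-bis(benzyloxy)benzaldehyde
Product: 14 1,2-bis(benzyloxy)-4-(2,2-dibromoethenyl)benzene
Conditions: CBr4 (2 equiv), PPh3 (4 equiv), CH2Cl2, 0 °C
Reagents that add atoms: carbon tetrabromide, BrC(Br)(Br)Br
Why: First stage of the Corey–Fuchs sequence (Ramirez dibromo-olefination): the ylide formed from PPh3 and CBr4 olefinates the aldehyde in a Wittig reaction.

Step 8
Reactants: 14 the dibromoalkene
Product: 16 methyl 3-[3,4-bis(benzyloxy)phenyl]prop-2-ynoate, via lithium acetylide 15 (not isolated)
Conditions: n-BuLi (2.1 equiv), THF, −78 °C; ClCO2Me, −78 → 0 °C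
Reagents that add atoms: methyl chloroformate, COC(=O)Cl
Why: Second stage of the Corey–Fuchs sequence: bromine–lithium exchange and Fritsch–Buttenberg–Wiechell rearrangement give the lithium acetylide, which is C-acylated by the chloroformate; benzyl ethers tolerate n-BuLi at −78 °C.

Step 9
Reactants: 12 the 2-arylphloroglucinol; 16 the aryl propiolate
Product: 17 methyl (2Z)-3-[3,4-bis(benzyloxy)phenyl]-3-(4-{5-(benzyloxy)-2-[4-(benzyloxy)phenyl]-7-methoxy-4-oxo-4H-chromen-3-yl}-3,5-dihydroxyphenoxy)prop-2-enoate
Conditions: Cs2CO3 (0.5 equiv), 16 (1.0 equiv), degassed DMF, 60 °C, argon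
Reagents that add atoms: none
Why: Oxa-Michael addition of a phenoxide to an aryl propiolate (first stage of the Ruhemann flavone synthesis); with half an equivalent of Cs2CO3 ring D is at most a monoanion, and the para oxygen, flanked by two hydrogens, should react in preference to the ortho oxygens, which lie over the twisted unit 1 and can hydrogen-bond to its C4 carbonyl. Anti addition should give mainly the Z vinyl ether, and the para adduct is recognisable because ring D keeps its symmetry.

Step 10
Reactants: 17 the para vinyl ether diol
Product: 18 methyl (2Z)-3-(3,5-bis(benzyloxy)-4-{5-(benzyloxy)-2-[4-(benzyloxy)phenyl]-7-methoxy-4-oxo-4H-chromen-3-yl}phenoxy)-3-[3,4-bis(benzyloxy)phenyl]prop-2-enoate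
Conditions: BnBr (2.5 equiv), K2CO3 (3 equiv), DMF, 50 °C
Reagents that add atoms: benzyl bromide, BrCc1ccccc1
Why: Williamson etherification of the two remaining phenols in a polar aprotic solvent, which favours O- over C-benzylation; the vinyl ether and the methyl ester are inert to carbonate.

Step 11
Reactants: 18 the hexabenzyl methyl ester
Product: 19 (2Z)-3-(3,5-bis(benzyloxy)-4-{5-(benzyloxy)-2-[4-(benzyloxy)phenyl]-7-methoxy-4-oxo-4H-chromen-3-yl}phenoxy)-3-[3,4-bis(benzyloxy)phenyl]prop-2-enoic acid
Conditions: LiOH·H2O (5 equiv), THF/MeOH/H2O, 40 °C; dilute aq HCl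
Reagents that add atoms: lithium hydroxide, [Li+].[OH-]
Why: Saponification of the methyl ester (acyl-oxygen cleavage); hydroxide should attack the ester carbonyl faster than the donor-substituted beta carbon, so the aryl vinyl ether survives, as does the pyranone of unit 1 at this temperature.

Step 12
Reactants: 19 the β-aryloxycinnamic acid
Product: 21 5-(benzyloxy)-2-[4-(benzyloxy)phenyl]-3-{5,7-bis(benzyloxy)-2-[3,4-bis(benzyloxy)phenyl]-4-oxo-4H-chromen-6-yl}-7-methoxy-4H-chromen-4-one (racemic about the biaryl axis), via mixed anhydride 20 (not isolated)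
Conditions: TFAA (1.3 equiv), CH2Cl2, 0 °C → rt; aq NaHCO3
Reagents that add atoms: none
Why: Intramolecular Friedel–Crafts acylation through the mixed trifluoroacetic anhydride (second stage of the Ruhemann flavone synthesis): the acyl carbon attacks the position ortho to the vinyl ether oxygen, which is also ortho and para to benzyloxy groups, and closes ring F. The two ortho positions are equivalent, so only the 6''-linked flavone can form, and the acid released should isomerise any E vinyl ether to the reactive Z form.

Step 13
Reactants: 21 the hexabenzyl ether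
Product: 22 3-[2-(3,4-dihydroxyphenyl)-5,7-dihydroxy-4-oxo-4H-chromen-6-yl]-5-hydroxy-2-(4-hydroxyphenyl)-7-methoxy-4H-chromen-4-one (target)
Conditions: H2 (1 atm), Pd/C (10 wt% Pd on carbon), THF/MeOH, rt
Reagents that add atoms: none
Why: Hydrogenolysis of six benzyl aryl ethers over palladium; the methyl ether is inert, and the conjugated C2=C3 bonds of chromen-4-ones are not normally reduced at one atmosphere.

## Compound list

1 | 1-(2,6-dihydroxy-4-methoxyphenyl)ethanone | CC(=O)c1c(O)cc(OC)cc1O | starting material
2 | 1-[2-(benzyloxy)-6-hydroxy-4-methoxyphenyl]ethanone | CC(=O)c1c(O)cc(OC)cc1OCc1ccccc1 | intermediate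
3 | 4-(benzyloxy)benzoyl chloride | O=C(Cl)c1ccc(OCc2ccccc2)cc1 | starting material
4 | 1-[2-(benzyloxy)-6-hydroxy-4-methoxyphenyl]-3-[4-(benzyloxy)phenyl]propane-1,3-dione | O=C(CC(=O)c1ccc(OCc2ccccc2)cc1)c1c(O)cc(OC)cc1OCc1ccccc1 | intermediate
5 | tert-butyl bromoacetate | CC(C)(C)OC(=O)CBr | starting material
6 | tert-butyl 3-[2-(benzyloxy)-6-hydroxy-4-methoxybenzoyl]-4-[4-(benzyloxy)phenyl]-4-oxobutanoate (racemic) | CC(C)(C)OC(=O)CC(C(=O)c1ccc(OCc2ccccc2)cc1)C(=O)c1c(O)cc(OC)cc1OCc1ccccc1 | intermediate
7 | 2-{5-(benzyloxy)-2-[4-(benzyloxy)phenyl]-7-methoxy-4-oxo-4H-chromen-3-yl}acetic acid | OC(=O)Cc1c(-c2ccc(OCc3ccccc3)cc2)oc2cc(OC)cc(OCc3ccccc3)c2c1=O | intermediate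
8 | methyl acetoacetate | COC(=O)CC(C)=O | starting material
9 | 5-(benzyloxy)-2-[4-(benzyloxy)phenyl]-3-[2-(1H-imidazol-1-yl)-2-oxoethyl]-7-methoxy-4H-chromen-4-one | O=C(Cc1c(-c2ccc(OCc3ccccc3)cc2)oc2cc(OC)cc(OCc3ccccc3)c2c1=O)n1ccnc1 | intermediate (not isolated)
10 | sodium lithium dianion of methyl acetoacetate (2,4-diide) | [Na+].[Li+].[CH2-]C(=O)[CH-]C(=O)OC | intermediate (not isolated)
11 | methyl 6-{5-(benzyloxy)-2-[4-(benzyloxy)phenyl]-7-methoxy-4-oxo-4H-chromen-3-yl}-3,5-dioxohexanoate | COC(=O)CC(=O)CC(=O)Cc1c(-c2ccc(OCc3ccccc3)cc2)oc2cc(OC)cc(OCc3ccccc3)c2c1=O | intermediate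
12 | 5-(benzyloxy)-2-[4-(benzyloxy)phenyl]-7-methoxy-3-(2,4,6-trihydroxyphenyl)-4H-chromen-4-one | COc1cc(OCc2ccccc2)c2c(=O)c(-c3c(O)cc(O)cc3O)c(-c3ccc(OCc4ccccc4)cc3)oc2c1 | intermediate
13 | 3,4-bis(benzyloxy)benzaldehyde | O=Cc1ccc(OCc2ccccc2)c(OCc2ccccc2)c1 | starting material
14 | 1,2-bis(benzyloxy)-4-(2,2-dibromoethenyl)benzene | BrC(Br)=Cc1ccc(OCc2ccccc2)c(OCc2ccccc2)c1 | intermediate
15 | lithium [3,4-bis(benzyloxy)phenyl]acetylide | [Li]C#Cc1ccc(OCc2ccccc2)c(OCc2ccccc2)c1 | intermediate (not isolated)
16 | methyl 3-[3,4-bis(benzyloxy)phenyl]prop-2-ynoate | COC(=O)C#Cc1ccc(OCc2ccccc2)c(OCc2ccccc2)c1 | intermediate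
17 | methyl (2Z)-3-[3,4-bis(benzyloxy)phenyl]-3-(4-{5-(benzyloxy)-2-[4-(benzyloxy)phenyl]-7-methoxy-4-oxo-4H-chromen-3-yl}-3,5-dihydroxyphenoxy)prop-2-enoate | COC(=O)/C=C(\Oc1cc(O)c(-c2c(-c3ccc(OCc4ccccc4)cc3)oc3cc(OC)cc(OCc4ccccc4)c3c2=O)c(O)c1)c1ccc(OCc2ccccc2)c(OCc2ccccc2)c1 | intermediate
18 | methyl (2Z)-3-(3,5-bis(benzyloxy)-4-{5-(benzyloxy)-2-[4-(benzyloxy)phenyl]-7-methoxy-4-oxo-4H-chromen-3-yl}phenoxy)-3-[3,4-bis(benzyloxy)phenyl]prop-2-enoate | COC(=O)/C=C(\Oc1cc(OCc2ccccc2)c(-c2c(-c3ccc(OCc4ccccc4)cc3)oc3cc(OC)cc(OCc4ccccc4)c3c2=O)c(OCc2ccccc2)c1)c1ccc(OCc2ccccc2)c(OCc2ccccc2)c1 | intermediate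
19 | (2Z)-3-(3,5-bis(benzyloxy)-4-{5-(benzyloxy)-2-[4-(benzyloxy)phenyl]-7-methoxy-4-oxo-4H-chromen-3-yl}phenoxy)-3-[3,4-bis(benzyloxy)phenyl]prop-2-enoic acid | OC(=O)/C=C(\Oc1cc(OCc2ccccc2)c(-c2c(-c3ccc(OCc4ccccc4)cc3)oc3cc(OC)cc(OCc4ccccc4)c3c2=O)c(OCc2ccccc2)c1)c1ccc(OCc2ccccc2)c(OCc2ccccc2)c1 | intermediate
20 | mixed anhydride of 19 with trifluoroacetic acid | O=C(OC(=O)C(F)(F)F)/C=C(\Oc1cc(OCc2ccccc2)c(-c2c(-c3ccc(OCc4ccccc4)cc3)oc3cc(OC)cc(OCc4ccccc4)c3c2=O)c(OCc2ccccc2)c1)c1ccc(OCc2ccccc2)c(OCc2ccccc2)c1 | intermediate (not isolated)
21 | 5-(benzyloxy)-2-[4-(benzyloxy)phenyl]-3-{5,7-bis(benzyloxy)-2-[3,4-bis(benzyloxy)phenyl]-4-oxo-4H-chromen-6-yl}-7-methoxy-4H-chromen-4-one (racemic axis) | COc1cc(OCc2ccccc2)c2c(=O)c(-c3c(OCc4ccccc4)cc4oc(-c5ccc(OCc6ccccc6)c(OCc6ccccc6)c5)cc(=O)c4c3OCc3ccccc3)c(-c3ccc(OCc4ccccc4)cc3)oc2c1 | intermediate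
22 | 3-[2-(3,4-dihydroxyphenyl)-5,7-dihydroxy-4-oxo-4H-chromen-6-yl]-5-hydroxy-2-(4-hydroxyphenyl)-7-methoxy-4H-chromen-4-one | COc1cc(O)c2c(=O)c(-c3c(O)cc4oc(-c5ccc(O)c(O)c5)cc(=O)c4c3O)c(-c3ccc(O)cc3)oc2c1 | target

## Step count and least certain steps

Total step count: 13. Longest linear sequence: 11 steps (from 1 to 22 through steps 1–6 and 9–13); steps 7 and 8 form a two-step branch to 16.

**Step 6 (key step).**
- What may go wrong: the chain may rest as its diketonate with the charge at C4, so that closure through the hindered C6 is slow. O-acylation to the 4-hydroxy-2-pyranone can then divert material, and long exposure to hot methoxide can open the pyranone of unit 1 (with retro-Claisen loss of the 4-benzyloxybenzoyl group if any hydroxide is present).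
- Fallback (cross-coupling in place of ring synthesis), setting out from 4 and rejoining at 12: bromination of 4 at the diketone carbon (NBS, CH2Cl2, 0 °C) would give the 2-bromo-1,3-diketone F1, and acid cyclodehydration (TFA) the 3-bromoflavone F2. Separately, phloroglucinol would be converted into 1,3,5-tris(methoxymethoxy)benzene F3 (MOMCl, i-Pr2NEt), and this by ortho-lithiation (n-BuLi, THF) and borylation with 2-isopropoxy-4,4,5,5-tetramethyl-1,3,2-dioxaborolane into the pinacol boronate F4. Suzuki–Miyaura coupling of F2 with F4 (Pd(OAc)2, SPhos, K3PO4, toluene/H2O, 90 °C) would give the tris(methoxymethyl) ether F5, and HCl in MeOH would release 12. The coupling is four-ortho-substituted and demanding, but it rests on known ligand-enabled couplings of 2,6-dialkoxyarylboron reagents and of 3-halochromones.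

**Step 9.**
- What may go wrong: poor site selectivity. Addition could occur through an ortho oxygen (which would lead on to the 8'' linkage) or through a ring carbon of the phloroglucinol (C-Michael addition, then lactonisation), because the three oxygens differ only in their steric surroundings.
- Fallback (temporary steric marking of the para oxygen), setting out from 12 and rejoining at 18: silylation with the bulky TIPSCl (imidazole, DMF, 0 °C) would give the para silyl ether F6, whose constitution follows from the retained symmetry of ring D. Benzylation (BnBr, K2CO3, DMF) would give the bis(benzyl) ether F7, and Bu4NF in THF the phenol F8. F8 has a single free hydroxyl and would add to 16 under the conditions of step 9 to give 18 directly.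

**Step 5.**
- What may go wrong: proton transfer from the acidic methylene of imidazolide 9 to the dianion (enolate or ketene formation in place of acylation), and lactonisation of 11 on acidic work-up.
- Fallback (neutral vinylogous acylation in place of dianion chemistry), setting out from 7 and rejoining at 11: oxalyl chloride with catalytic DMF would give the acid chloride F9. This would be combined at −78 °C → rt in CH2Cl2 with (1Z)-1-methoxy-1,3-bis(trimethylsilyloxy)buta-1,3-diene F10, the bis(silyl enol ether) of 8, which reacts at its terminal carbon. Dilute acid would then release 11.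

**Step 3.**
- What may go wrong: alkylation at the phenol oxygen or at an enolate oxygen in place of the diketone carbon, favoured if the diketone rests as its cyclic hemiketal.
- Fallback (side arm installed before the diketone), setting out from 2 and rejoining at 6: the dilithio species of 2 (LiN(SiMe3)2, 2.2 equiv, THF, −78 °C) would be alkylated at carbon by 5 to give tert-butyl 4-[2-(benzyloxy)-6-hydroxy-4-methoxyphenyl]-4-oxobutanoate F11. Acylation of F11 at the carbon alpha to the ketone with 3 (LiN(SiMe3)2, 3.2 equiv), as in step 2, would give 6.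

**Step 12.**
- What may go wrong: trifluoroacetylation of the very electron-rich ring D before ring closure, acid-induced loss of a benzyl group, or closure of the E isomer onto ring E to an indenone.
- Fallback (ring F by diketone cyclodehydration, with regiochemistry fixed by the single free hydroxyl), setting out from 12 by way of F6, F7 and F8 and rejoining at 21: C-acetylation of F8 ortho to its hydroxyl (Ac2O, BF3·OEt2, CH2Cl2, 0 °C → rt) would give the 2-hydroxyacetophenone F12. Acylation of its dilithio species with 3,4-bis(benzyloxy)benzoyl chloride (LiN(SiMe3)2, THF) would give the 1,3-diketone F13, and acid cyclodehydration (TFA, CH2Cl2) would give 21.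

## Further compounds

F1 | step 6 | 1-[2-(benzyloxy)-6-hydroxy-4-methoxyphenyl]-3-[4-(benzyloxy)phenyl]-2-bromopropane-1,3-dione (racemic) | O=C(C(Br)C(=O)c1ccc(OCc2ccccc2)cc1)c1c(O)cc(OC)cc1OCc1ccccc1
F2 | step 6 | 5-(benzyloxy)-2-[4-(benzyloxy)phenyl]-3-bromo-7-methoxy-4H-chromen-4-one | COc1cc(OCc2ccccc2)c2c(=O)c(Br)c(-c3ccc(OCc4ccccc4)cc3)oc2c1
F3 | step 6 | 1,3,5-tris(methoxymethoxy)benzene | COCOc1cc(OCOC)cc(OCOC)c1
F4 | step 6 | 4,4,5,5-tetramethyl-2-[2,4,6-tris(methoxymethoxy)phenyl]-1,3,2-dioxaborolane | COCOc1cc(OCOC)c(B2OC(C)(C)C(C)(C)O2)c(OCOC)c1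
F5 | step 6 | 5-(benzyloxy)-2-[4-(benzyloxy)phenyl]-7-methoxy-3-[2,4,6-tris(methoxymethoxy)phenyl]-4H-chromen-4-one | COCOc1cc(OCOC)c(-c2c(-c3ccc(OCc4ccccc4)cc3)oc3cc(OC)cc(OCc4ccccc4)c3c2=O)c(OCOC)c1
F6 | step 9 | 5-(benzyloxy)-2-[4-(benzyloxy)phenyl]-3-{2,6-dihydroxy-4-[(triisopropylsilyl)oxy]phenyl}-7-methoxy-4H-chromen-4-one | COc1cc(OCc2ccccc2)c2c(=O)c(-c3c(O)cc(O[Si](C(C)C)(C(C)C)C(C)C)cc3O)c(-c3ccc(OCc4ccccc4)cc3)oc2c1
F7 | step 9 | 5-(benzyloxy)-2-[4-(benzyloxy)phenyl]-3-{2,6-bis(benzyloxy)-4-[(triisopropylsilyl)oxy]phenyl}-7-methoxy-4H-chromen-4-one | COc1cc(OCc2ccccc2)c2c(=O)c(-c3c(OCc4ccccc4)cc(O[Si](C(C)C)(C(C)C)C(C)C)cc3OCc3ccccc3)c(-c3ccc(OCc4ccccc4)cc3)oc2c1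
F8 | step 9 | 5-(benzyloxy)-2-[4-(benzyloxy)phenyl]-3-[2,6-bis(benzyloxy)-4-hydroxyphenyl]-7-methoxy-4H-chromen-4-one | COc1cc(OCc2ccccc2)c2c(=O)c(-c3c(OCc4ccccc4)cc(O)cc3OCc3ccccc3)c(-c3ccc(OCc4ccccc4)cc3)oc2c1
F9 | step 5 | 2-{5-(benzyloxy)-2-[4-(benzyloxy)phenyl]-7-methoxy-4-oxo-4H-chromen-3-yl}acetyl chloride | O=C(Cl)Cc1c(-c2ccc(OCc3ccccc3)cc2)oc2cc(OC)cc(OCc3ccccc3)c2c1=O
F10 | step 5 | (1Z)-1-methoxy-1,3-bis(trimethylsilyloxy)buta-1,3-diene | CO/C(O[Si](C)(C)C)=C/C(=C)O[Si](C)(C)C
F11 | step 3 | tert-butyl 4-[2-(benzyloxy)-6-hydroxy-4-methoxyphenyl]-4-oxobutanoate | CC(C)(C)OC(=O)CCC(=O)c1c(O)cc(OC)cc1OCc1ccccc1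
F12 | step 12 | 3-[3-acetyl-2,6-bis(benzyloxy)-4-hydroxyphenyl]-5-(benzyloxy)-2-[4-(benzyloxy)phenyl]-7-methoxy-4H-chromen-4-one | CC(=O)c1c(O)cc(OCc2ccccc2)c(-c2c(-c3ccc(OCc4ccccc4)cc3)oc3cc(OC)cc(OCc4ccccc4)c3c2=O)c1OCc1ccccc1
F13 | step 12 | 1-(2,4-bis(benzyloxy)-3-{5-(benzyloxy)-2-[4-(benzyloxy)phenyl]-7-methoxy-4-oxo-4H-chromen-3-yl}-6-hydroxyphenyl)-3-[3,4-bis(benzyloxy)phenyl]propane-1,3-dione | O=C(CC(=O)c1ccc(OCc2ccccc2)c(OCc2ccccc2)c1)c1c(O)cc(OCc2ccccc2)c(-c2c(-c3ccc(OCc4ccccc4)cc3)oc3cc(OC)cc(OCc4ccccc4)c3c2=O)c1OCc1ccccc1
A1 | alternative 1 | 2',4',6'-trihydroxy-3'-{5-(benzyloxy)-2-[4-(benzyloxy)phenyl]-7-methoxy-4-oxo-4H-chromen-3-yl}-3,4-bis(benzyloxy)chalcone | COc1cc(OCc2ccccc2)c2c(=O)c(-c3c(O)cc(O)c(C(=O)/C=C/c4ccc(OCc5ccccc5)c(OCc5ccccc5)c4)c3O)c(-c3ccc(OCc4ccccc4)cc3)oc2c1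
A2 | alternative 1 | 5-{5-(benzyloxy)-2-[4-(benzyloxy)phenyl]-7-methoxy-4-oxo-4H-chromen-3-yl}-6-{(3E)-4-[3,4-bis(benzyloxy)phenyl]-2-oxobut-3-en-1-yl}-4-hydroxy-2H-pyran-2-one | O=C(Cc1oc(=O)cc(O)c1-c2c(-c3ccc(OCc4ccccc4)cc3)oc3cc(OC)cc(OCc4ccccc4)c3c2=O)/C=C/c1ccc(OCc2ccccc2)c(OCc2ccccc2)c1
A3 | alternative 2 | hexabenzyl ether of the target (same compound as 21) | COc1cc(OCc2ccccc2)c2c(=O)c(-c3c(OCc4ccccc4)cc4oc(-c5ccc(OCc6ccccc6)c(OCc6ccccc6)c5)cc(=O)c4c3OCc3ccccc3)c(-c3ccc(OCc4ccccc4)cc3)oc2c1
A4 | alternative 2 | (2Z)-β-aryloxycinnamic acid (same compound as 19) | OC(=O)/C=C(\Oc1cc(OCc2ccccc2)c(-c2c(-c3ccc(OCc4ccccc4)cc3)oc3cc(OC)cc(OCc4ccccc4)c3c2=O)c(OCc2ccccc2)c1)c1ccc(OCc2ccccc2)c(OCc2ccccc2)c1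
A5 | alternative 3 | 5-(benzyloxy)-2-[4-(benzyloxy)phenyl]-3-{2-hydroxy-4-[(4-methoxybenzyl)oxy]-6-[(triisopropylsilyl)oxy]phenyl}-7-methoxy-4H-chromen-4-one | COc1cc(OCc2ccccc2)c2c(=O)c(-c3c(O)cc(OCc4ccc(OC)cc4)cc3O[Si](C(C)C)(C(C)C)C(C)C)c(-c3ccc(OCc4ccccc4)cc3)oc2c1
A6 | alternative 3 | 5-(benzyloxy)-2-[4-(benzyloxy)phenyl]-7-methoxy-3-{[(triisopropylsilyl)oxy]ethynyl}-4H-chromen-4-one | COc1cc(OCc2ccccc2)c2c(=O)c(C#CO[Si](C(C)C)(C(C)C)C(C)C)c(-c3ccc(OCc4ccccc4)cc3)oc2c1
A7 | alternative 3 | 3-[(4-methoxybenzyl)oxy]cyclobut-2-en-1-one | COc1ccc(COC2=CC(=O)C2)cc1
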